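The route exploits the γ-hydroxy enone of ring B. The array O=C2–C3=C4–C4a–OH is a 2-silyloxyfuran in disguise: the exocyclic oxygen becomes the ketone and the ring oxygen becomes the tertiary alcohol. The bonds C4a–C8a and C1–C2 are therefore disconnected. In the forward direction, one thermal intramolecular furan Diels–Alder reaction, followed by hydrolytic opening of the oxygen bridge, closes rings A and B and sets C4a and C8a of the trans-decalin. The precursor is a 2-(triisopropylsilyloxy)furan. It carries the bromocyclopentyl ring C at C3 and, at C4a, the linalool-derived C5 carbinol carbon, from which the C6–C7 chain leads to the C8 isopropenyl ketone.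

Key step: step 16

Remarks and assumptions
- Locants: naphthalen-2(1H)-one locants C1–C8a are used for every intermediate. Ring A = C4a, C5, C6, C7, C8, C8a. Ring B = C1, C2, C3, C4, C4a, C8a. Ring C = cyclopentane C1′–C5′ (C1′ quaternary, C2′ gem-dimethyl, C3′ CHBr).
- Reading of the target: (4aR,5R,8S,8aS,1′R,3′R). It is a trans-decalin with C4a–OH and C8a–CH3 axial and anti, C5–OH axial, and C5–CH3 and C8–Br equatorial. On ring C the bromine is cis to the decalin substituent.
- Assumption: (1S,3R)-(−)-camphoric acid, (R)-(−)-linalool and isopropenylmagnesium bromide are bought in high enantiomeric purity where relevant. This camphoric acid series already holds C1′ and the gem-dimethyl group. The C1′ descriptor changes from S to R only through the priority switch when CO2H is replaced.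
- Order of events: both linalool alkenes are cleaved before the isopropenyl group exists, because ozone would not spare it. C8 stays an alcohol until acetylide addition and hydroalumination are over, because an enone would not survive them.

Step 1
Reactants: 1 (1S,3R)-camphoric acid
Product: 2 (1S,3R)-1,2,2-trimethylcyclopentane-1,3-dimethanol
Conditions: LiAlH4, THF, 0 °C to reflux
Reagents that add atoms: none
Why: LiAlH4 reduction of carboxylic acids takes both carboxyl groups, the hindered C1′ one included, to primary alcohols without touching C1′ or C3′.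

Step 2
Reactants: 2 (1S,3R)-1,2,2-trimethylcyclopentane-1,3-dimethanol
Product: 3 (1S,3R)-1,2,2-trimethylcyclopentane-1,3-dicarbaldehyde
Conditions: (COCl)2, DMSO, CH2Cl2, −78 °C; Et3N, −78 to 0 °C
Reagents that add atoms: none
Why: Swern oxidation stops cleanly at the dialdehyde and avoids the lactone that oxoammonium oxidants make from 1,5-diols, and any epimerisation at C3′ is harmless because this centre is erased in step 3.

Step 3
Reactants: 3 (1S,3R)-1,2,2-trimethylcyclopentane-1,3-dicarbaldehyde
Product: 4 (1S)-3-[(tert-butyldimethylsilyloxy)methylidene]-1,2,2-trimethylcyclopentane-1-carbaldehyde (E/Z mixture)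
Conditions: TBSOTf, Et3N, CH2Cl2, 0 °C
Reagents that add atoms: tert-butyldimethylsilyl triflate, CC(C)(C)[Si](C)(C)OS(=O)(=O)C(F)(F)F
Why: Soft enolisation with a silyl triflate and an amine can engage only the C3′ formyl group, since the C1′ aldehyde has no α-hydrogen, so the two aldehydes are differentiated as enol silane and free aldehyde.

Step 4
Reactants: 4 (1S)-3-[(tert-butyldimethylsilyloxy)methylidene]-1,2,2-trimethylcyclopentane-1-carbaldehyde
Product: 5 (1S)-1,2,2-trimethyl-3-oxocyclopentane-1-carbaldehyde
Conditions: O3, pyridine, CH2Cl2, −78 °C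
Reagents that add atoms: ozone, [O-][O+]=O
Why: Ozonolysis cleaves the electron-rich enol ether far faster than it oxidises the aldehyde, excising the former formyl carbon as silyl formate and leaving the C3′ ketone, while pyridine decomposes the carbonyl oxide so that no separate reductant is needed.

Step 5
Reactants: 5 (1S)-1,2,2-trimethyl-3-oxocyclopentane-1-carbaldehyde
Product: 6 (3R)-3-ethynyl-2,2,3-trimethylcyclopentan-1-one
Conditions: dimethyl (1-diazo-2-oxopropyl)phosphonate, K2CO3, MeOH, 0 °C to rt
Reagents that add atoms: dimethyl (1-diazo-2-oxopropyl)phosphonate, COP(=O)(OC)C(=[N+]=[N-])C(C)=O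
Why: Ohira–Bestmann (Seyferth–Gilbert) homologation turns the non-enolisable aldehyde into the terminal alkyne under mild carbonate conditions, the aldehyde being much more electrophilic than the α-quaternary cyclopentanone.

Step 6
Reactants: 6 (3R)-3-ethynyl-2,2,3-trimethylcyclopentan-1-one
Product: 7 (1S,3R)-3-ethynyl-2,2,3-trimethylcyclopentan-1-ol (OH trans to ethynyl)
Conditions: (3aR)-1-methyl-3,3-diphenyltetrahydro-1H,3H-pyrrolo[1,2-c][1,3,2]oxazaborole ((R)-Me-CBS, 20 mol %), catecholborane, toluene, −78 to −40 °C; then MeOH, water
Reagents that add atoms: none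
Why: Corey–Bakshi–Shibata reduction, in which the (R)-oxazaborolidine tells the quaternary C2′ flank from the C4′ methylene and delivers hydride to the face carrying the slim ethynyl group (the face the substrate also prefers), sets the (S)-carbinol trans to the alkyne, and catecholborane at low temperature does not hydroborate the alkyne.

Step 7
Reactants: 7 (1S,3R)-3-ethynyl-2,2,3-trimethylcyclopentan-1-ol
Product: 8 (1R,3R)-3-bromo-1-ethynyl-1,2,2-trimethylcyclopentane (Br cis to ethynyl)
Conditions: CBr4, PPh3, CH2Cl2, 0 °C to reflux
Reagents that add atoms: carbon tetrabromide, BrC(Br)(Br)Br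
Why: Appel reaction, in which bromide displaces the oxyphosphonium group by SN2 with inversion, a process that cyclopentyl carbons tolerate even next to a quaternary centre, sets the (3′R)-bromide cis to the ethynyl group.

Step 8
Reactants: 9 (R)-linalool
Product: 10 (R)-linalool triethylsilyl ether
Conditions: TESOTf, 2,6-lutidine, CH2Cl2, 0 °C
Reagents that add atoms: triethylsilyl triflate, CC[Si](CC)(CC)OS(=O)(=O)C(F)(F)F
Why: Silylation with a silyl triflate and 2,6-lutidine is the standard way to cap a tertiary allylic alcohol, and the C5 stereocentre is carried over unchanged from the chiral pool.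

Step 9
Reactants: 10 (R)-linalool triethylsilyl ether
Product: 11 (2R)-2-methyl-2-(triethylsilyloxy)pentanedial
Conditions: O3, pyridine, CH2Cl2, −78 °C
Reagents that add atoms: ozone, [O-][O+]=O
Why: Twofold ozonolysis (pyridine-mediated reductive variant) cleaves both alkenes at once and delivers two very different aldehydes, the hindered non-enolisable one that becomes C4a and the unhindered one that becomes C8.

Step 10
Reactants: 11 (2R)-2-methyl-2-(triethylsilyloxy)pentanedial; 12 isopropenylmagnesium bromide
Product: 13 (2R)-5-hydroxy-2,6-dimethyl-2-(triethylsilyloxy)hept-6-enal (epimers at the carbinol carbon, future C8; present mainly as its six-membered lactol)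
Conditions: 12 (1.0 equiv, slow addition), THF, −78 °C
Reagents that add atoms: none
Why: Chemoselective Grignard addition, with one equivalent at low temperature attacking the unhindered C8 aldehyde rather than the neopentyl-type α-silyloxy aldehyde and the new alkoxide then masking the latter as a lactolate, installs C8a, C1 and the C8a methyl, the C8 configuration being irrelevant because it is oxidised in step 14.

Step 11
Reactants: 8 (1R,3R)-3-bromo-1-ethynyl-1,2,2-trimethylcyclopentane; 13 (2R)-5-hydroxy-2,6-dimethyl-2-(triethylsilyloxy)hept-6-enal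
Product: 15 propargylic diol, via alkynylmagnesium bromide 14 (not isolated)
Conditions: 8 (2.2 equiv), EtMgBr, THF, 0 to 40 °C; then 13, 0 °C to rt
Reagents that add atoms: none
Why: Addition of an alkynyl Grignard reagent to a lactol, in which the first equivalent deprotonates the lactol (and is recovered as 8) and the second adds to the open aldehyde, forms C4–C4a, magnesium alkoxides being chosen because they neither provoke migration of the neighbouring triethylsilyl group nor attack the hindered bromide, and the C4a configuration is irrelevant because this carbon becomes sp2 in step 15.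

Step 12
Reactants: 15 propargylic diol
Product: 17 Z-vinyl iodide diol, via cyclic alkenylalanate 16 (not isolated)
Conditions: NaAlH2(OCH2CH2OMe)2 (Red-Al), THF, 0 °C to rt; then I2, −78 to 0 °C
Reagents that add atoms: iodine, II
Why: Hydroxyl-directed trans-hydroalumination of the propargylic alcohol places aluminium on C3 within a five-membered chelate, and iodinolysis with retention gives the Z-iodide in which C–I is cis to C4a, as lactonisation requires.

Step 13
Reactants: 17 Z-vinyl iodide diol
Product: 18 hydroxy butenolide
Conditions: PdCl2(PPh3)2 (5 mol %), CO (1 atm), Et3N, THF, 50 °C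
Reagents that add atoms: carbon monoxide, [C-]#[O+]
Why: Palladium-catalysed carbonylative lactonisation (oxidative addition of the vinyl iodide to zerovalent palladium, CO insertion, capture of the acylpalladium by the cis C4a hydroxyl) introduces C2 and closes the butenolide, the remote C8 hydroxyl and the unactivated alkyl bromide being unable to compete.

Step 14
Reactants: 18 hydroxy butenolide
Product: 19 enone butenolide
Conditions: Dess–Martin periodinane, CH2Cl2, 0 °C to rt
Reagents that add atoms: none
Why: Dess–Martin oxidation converts the allylic alcohol into the isopropenyl ketone under nearly neutral conditions that leave the butenolide, the silyl ether and the bromide alone.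

Step 15
Reactants: 19 enone butenolide
Product: 20 silyloxyfuran enone (cycloaddition precursor)
Conditions: TIPSOTf (1.0 equiv), Et3N, CH2Cl2, −78 to −20 °C; filtration through Et3N-deactivated silica
Reagents that add atoms: triisopropylsilyl triflate, CC(C)[Si](C(C)C)(C(C)C)OS(=O)(=O)C(F)(F)F
Why: Soft enolisation of a butenolide to a 2-silyloxyfuran is driven by aromatisation and concerns by far the most acidic C–H of the molecule (C4a–H), so one equivalent of triflate at low temperature should leave the C7 position of the ketone unsilylated.

Step 16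
Reactants: 20 silyloxyfuran enone
Product: 22 trans-fused 4a-hydroxy-2,8-dione C5 triethylsilyl ether, via oxa-bridged cycloadduct 21 (not isolated)
Conditions: toluene (0.01 M), BHT, 2,6-di-tert-butyl-4-methylpyridine (cat.), base-washed sealed tube, 110 °C; then 0.1 M aq HCl, THF, 0 °C
Reagents that add atoms: none
Why: A concerted, suprafacial [4π+2π] cycloaddition joins the furan diene C2=C3–C4=C4a to the enone alkene C8a=C1, and brief aqueous acid then ionises the strained bridgehead silyl ketal 21 at its C2–O(bridge) bond, silicon going to water, which leaves the C2 ketone, the C3=C4 alkene and the C4a hydroxyl, makes the otherwise reversible furan cycloaddition irreversible and cannot end in a phenol because C8a is quaternary. The closest known reaction types are intramolecular furan Diels–Alder reactions of 2-alkylfurans carrying the same four-atom keto tether and cycloadditions of 2-silyloxy- and 2-amidofurans whose oxygen bridge opens to a 4-hydroxycyclohexenone. Ring B closes as the six-membered ring of the cycloaddition itself (first as a 7-oxanorbornene), and ring A closes in the fused mode as a six-membered ring because the C5–C6–C7–C8 tether, folded like a chair, ties C4a to C8a. The relation of C8a to C4a is fixed by the tether, which can only lie exo, on the side of the oxygen bridge, so that the C8a methyl points endo, away from the bridge, and the decalin emerges trans-fused with methyl and hydroxyl on opposite faces. The absolute sense is fixed by the C5 stereocentre, which selects the furan face through the chair that keeps the C5 methyl equatorial and antiperiplanar to the forming C4a–C8a bond and the C5–O bond axial and close to the furan plane, thereby avoiding a syn-axial methyl/methyl contact with the C8a methyl and keeping the withdrawing C–O bond out of conjugation with the diene. Regioselectivity is the selectivity at stake, since the silyloxy group polarises C4a towards C1 while the target needs C4a–C8a and C1–C2; the short tether enforces the latter, and Lewis acids, which would favour a vinylogous Mukaiyama–Michael attack of C4a on C1, are avoided in favour of dilute, base-buffered thermal conditions with a radical inhibitor.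

Step 17
Reactants: 22 trans-fused 4a-hydroxy-2,8-dione C5 triethylsilyl ether
Product: 23 axial C8 alcohol (8R; C8–OH syn to C4a–OH, anti to the C8a methyl)
Conditions: LiBH(s-Bu)3 (L-Selectride, 2.2 equiv), THF, −78 °C
Reagents that add atoms: none
Why: Bulky trialkylborohydride reduction, in which the saturated C8 ketone is the more electrophilic carbonyl while the enone is shielded at C2 by ring C and at C4 by the C8a methyl, the C5 silyloxy group and the C4a alkoxide, proceeds along the equatorial trajectory from the face opposite the axial C4a oxygen and so sets the axial alcohol.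

Step 18
Reactants: 23 axial C8 alcohol
Product: 24 dibromide C5 triethylsilyl ether (8S, equatorial bromide)
Conditions: CBr4, PPh3, toluene, rt to 70 °C
Reagents that add atoms: carbon tetrabromide, BrC(Br)(Br)Br
Why: Appel reaction on an axial neopentyl-type cyclohexanol, a conversion known to give equatorial bromides in trans-decalin terpenoids, activates only the secondary hydroxyl and lets bromide displace it with inversion, while the electron-poor C8a (flanked by C4a–O and the C1–C2 keto unit) discourages methyl migration.

Step 19
Reactants: 24 dibromide C5 triethylsilyl ether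
Product: 25 target CNP0216929.1
Conditions: HF·pyridine, THF, 0 °C to rt
Reagents that add atoms: none
Why: Fluoride-mediated cleavage of the tertiary triethylsilyl ether with buffered HF is mild enough for both secondary bromides and the γ-hydroxy enone and touches no stereocentre.

Compound list
1 | (1S,3R)-camphoric acid, (1S,3R)-1,2,2-trimethylcyclopentane-1,3-dicarboxylic acid | CC1(C)[C@H](C(=O)O)CC[C@]1(C)C(=O)O | starting material
2 | (1S,3R)-1,2,2-trimethylcyclopentane-1,3-dimethanol | CC1(C)[C@H](CO)CC[C@]1(C)CO | intermediate
3 | (1S,3R)-1,2,2-trimethylcyclopentane-1,3-dicarbaldehyde | CC1(C)[C@H](C=O)CC[C@]1(C)C=O | intermediate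
4 | (1S)-3-[(tert-butyldimethylsilyloxy)methylidene]-1,2,2-trimethylcyclopentane-1-carbaldehyde, E/Z mixture | CC1(C)C(=CO[Si](C)(C)C(C)(C)C)CC[C@]1(C)C=O | intermediate
5 | (1S)-1,2,2-trimethyl-3-oxocyclopentane-1-carbaldehyde | CC1(C)C(=O)CC[C@]1(C)C=O | intermediate
6 | (3R)-3-ethynyl-2,2,3-trimethylcyclopentan-1-one | CC1(C)C(=O)CC[C@]1(C)C#C | intermediate
7 | (1S,3R)-3-ethynyl-2,2,3-trimethylcyclopentan-1-ol, OH trans to ethynyl | CC1(C)[C@@H](O)CC[C@]1(C)C#C | intermediate
8 | (1R,3R)-3-bromo-1-ethynyl-1,2,2-trimethylcyclopentane, Br cis to ethynyl (ring C alkyne) | CC1(C)[C@H](Br)CC[C@]1(C)C#C | intermediate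
9 | (R)-linalool, (3R)-3,7-dimethylocta-1,6-dien-3-ol | C=C[C@](C)(O)CCC=C(C)C | starting material
10 | (R)-linalool triethylsilyl ether | C=C[C@](C)(O[Si](CC)(CC)CC)CCC=C(C)C | intermediate
11 | (2R)-2-methyl-2-(triethylsilyloxy)pentanedial | O=C[C@](C)(O[Si](CC)(CC)CC)CCC=O | intermediate
12 | isopropenylmagnesium bromide | C=C(C)[Mg]Br | starting material
13 | (2R)-5-hydroxy-2,6-dimethyl-2-(triethylsilyloxy)hept-6-enal, carbinol epimers, drawn open-chain, present mainly as the six-membered lactol | O=C[C@](C)(O[Si](CC)(CC)CC)CCC(O)C(C)=C | intermediate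
14 | alkynylmagnesium bromide of 8 | CC1(C)[C@H](Br)CC[C@]1(C)C#C[Mg]Br | intermediate
15 | propargylic diol: ring C–C3≡C4–C4aH(OH)–C5(CH3)(OSiEt3)–C6H2–C7H2–C8H(OH)–C8a(CH3)=C1H2; C5 R, ring C as in 8, epimers at C4a and C8 | CC1(C)[C@H](Br)CC[C@]1(C)C#CC(O)[C@](C)(O[Si](CC)(CC)CC)CCC(O)C(C)=C | intermediate
16 | cyclic alkenylalanate: five-membered O–Al–C3=C4–C4a chelate, C8 oxygen bound to a second aluminate, disodium salt | [Na+].[Na+].COCCO[Al-]1(OCCOC)OC([C@](C)(O[Si](CC)(CC)CC)CCC(O[Al-]([H])(OCCOC)OCCOC)C(C)=C)C=C1[C@@]2(C)CC[C@@H](Br)C2(C)C | intermediate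
17 | Z-vinyl iodide diol: iodine on C3, cis to C4a; otherwise as 15 | I/C(=C\C(O)[C@](C)(O[Si](CC)(CC)CC)CCC(O)C(C)=C)[C@@]1(C)CC[C@@H](Br)C1(C)C | intermediate
18 | hydroxy butenolide: furan-2(5H)-one with ring C on C3 and the C5–C8 chain on C4a, free C8 allylic alcohol; C5 R, 1′R,3′R, epimers at C4a and C8 | O=C1OC([C@](C)(O[Si](CC)(CC)CC)CCC(O)C(C)=C)C=C1[C@@]2(C)CC[C@@H](Br)C2(C)C | intermediate
19 | enone butenolide: as 18 with the C8 isopropenyl ketone, epimers at C4a | O=C1OC([C@](C)(O[Si](CC)(CC)CC)CCC(=O)C(C)=C)C=C1[C@@]2(C)CC[C@@H](Br)C2(C)C | intermediate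
20 | silyloxyfuran enone: 2-(triisopropylsilyloxy)furan, ring C (1′R,3′R) on C3, (5R)-C5(CH3)(OSiEt3)–C6H2–C7H2–C8(=O)–C8a(CH3)=C1H2 on C4a | C=C(C)C(=O)CC[C@@](C)(O[Si](CC)(CC)CC)c1oc(O[Si](C(C)C)(C(C)C)C(C)C)c([C@@]2(C)CC[C@@H](Br)C2(C)C)c1 | intermediate
21 | oxa-bridged cycloadduct: 7-oxanorbornene with oxygen bridging C2 and C4a, OSi(i-Pr)3 on C2, tether exo, C8a methyl endo | CC1(C)[C@H](Br)CC[C@]1(C)C1=C[C@]2(O3)[C@](C)(O[Si](CC)(CC)CC)CCC(=O)[C@@]2(C)C[C@]13O[Si](C(C)C)(C(C)C)C(C)C | intermediate
22 | (4aR,5R,8aS) trans-fused 4a-hydroxy-2,8-dione, C3=C4 enone, C5 triethylsilyl ether, ring C 1′R,3′R | CC1(C)[C@H](Br)CC[C@]1(C)C1=C[C@]2(O)[C@](C)(O[Si](CC)(CC)CC)CCC(=O)[C@@]2(C)CC1=O | intermediate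
23 | axial C8 alcohol (4aR,5R,8R,8aR): C8–OH syn-diaxial to C4a–OH | CC1(C)[C@H](Br)CC[C@]1(C)C1=C[C@]2(O)[C@](C)(O[Si](CC)(CC)CC)CC[C@@H](O)[C@@]2(C)CC1=O | intermediate
24 | dibromide C5 triethylsilyl ether (4aR,5R,8S,8aS), equatorial C8 bromide | CC1(C)[C@H](Br)CC[C@]1(C)C1=C[C@]2(O)[C@](C)(O[Si](CC)(CC)CC)CC[C@H](Br)[C@@]2(C)CC1=O | intermediate
25 | (4aR,5R,8S,8aS)-8-bromo-3-[(1R,3R)-3-bromo-1,2,2-trimethylcyclopentyl]-4a,5-dihydroxy-5,8a-dimethyl-4a,5,6,7,8,8a-hexahydronaphthalen-2(1H)-one | CC1(C)[C@H](Br)CC[C@]1(C)C1=C[C@]2(O)[C@](C)(O)CC[C@H](Br)[C@@]2(C)CC1=O | target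

Total step count: 19. Longest linear sequence: 16 (steps 1–7 and 11–19).

Steps most likely to fail

**Step 16 (key step).** Bond formation between the two fully substituted carbons C4a and C8a, next to the quaternary C5, may be too slow at temperatures the furan tolerates. Cycloreversion, vinylogous loss of the C5 silyloxy group from the electron-rich furan, or Michael-type attack of C4a on C1 could then take over. The fallback keeps the same bonds but uses a different diene. A bromine atom replaces the silyloxy group, since a halogen on the remote furan α-carbon is known to accelerate intramolecular furan Diels–Alder reactions and to make them more exergonic. Setting out from 18, reduction of the lactone with i-Bu2AlH to the lactol and mild acid dehydration give the 2,4-disubstituted furan alcohol F1. NBS brominates the only free α-position (C2) to the 2-bromofuran alcohol F2. Dess–Martin oxidation gives the bromofuran enone F3. Heating in toluene over solid NaHCO3 should give the bridged α-bromo ether F4. Its hydrolysis with aqueous NaHCO3 opens the bridge and comes back to the route at 22.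

**Step 18.** The axial oxyphosphonium group is antiperiplanar to the axial C7 hydrogen and to the C8a methyl. Elimination towards C7 or a 1,2-methyl shift may therefore outrun the hindered substitution, and the neighbouring C4a hydroxyl may tie up phosphorus. The fallback uses the syn-diaxial 1,3-diol as a handle. From 23, SOCl2/pyridine gives the cyclic sulfite F5. RuCl3 (cat.)/NaIO4 oxidises it to the cyclic sulfate F6. LiBr in THF opens the sulfate at the secondary carbon C8 with inversion to the lithium C4a-sulfate of the equatorial bromide F7. Dilute H2SO4 in wet THF hydrolyses the sulfate ester together with the triethylsilyl ether, which comes back to the route at 25.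

**Step 15.** Enol silylation of the C8 ketone at C7 may compete with furan formation, and residual silyl triflate may trigger Michael-type closure of the new silyloxyfuran onto the enone. The fallback makes the furan first and the enone last. From 18, Ac2O/pyridine gives the C8 acetate F8. TIPSOTf/Et3N then meets no enolisable ketone and gives the silyloxyfuran acetate F9. i-Bu2AlH at −78 °C removes the acetyl group to give the silyloxyfuran alcohol F10. Non-acidic oxidation with Pr4N[RuO4] (cat.)/N-methylmorpholine N-oxide over molecular sieves comes back to the route at 20.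

Further compounds
F1 | step 16 | 2,4-disubstituted furan alcohol | C=C(C)C(O)CC[C@@](C)(O[Si](CC)(CC)CC)c1occ([C@@]2(C)CC[C@@H](Br)C2(C)C)c1
F2 | step 16 | 2-bromofuran alcohol | C=C(C)C(O)CC[C@@](C)(O[Si](CC)(CC)CC)c1oc(Br)c([C@@]2(C)CC[C@@H](Br)C2(C)C)c1
F3 | step 16 | bromofuran enone | C=C(C)C(=O)CC[C@@](C)(O[Si](CC)(CC)CC)c1oc(Br)c([C@@]2(C)CC[C@@H](Br)C2(C)C)c1
F4 | step 16 | bridged α-bromo ether | CC1(C)[C@H](Br)CC[C@]1(C)C1=C[C@]2(O3)[C@](C)(O[Si](CC)(CC)CC)CCC(=O)[C@@]2(C)C[C@]13Br
F5 | step 18 | cyclic sulfite of the C4a,C8-diol | CC1(C)[C@H](Br)CC[C@]1(C)C1=C[C@]2(O3)[C@](C)(O[Si](CC)(CC)CC)CC[C@@H](OS3=O)[C@@]2(C)CC1=O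
F6 | step 18 | cyclic sulfate of the C4a,C8-diol | CC1(C)[C@H](Br)CC[C@]1(C)C1=C[C@]2(O3)[C@](C)(O[Si](CC)(CC)CC)CC[C@@H](OS3(=O)=O)[C@@]2(C)CC1=O
F7 | step 18 | lithium C4a-sulfate of the equatorial bromide | CC1(C)[C@H](Br)CC[C@]1(C)C1=C[C@]2(OS(=O)(=O)[O-])[C@](C)(O[Si](CC)(CC)CC)CC[C@H](Br)[C@@]2(C)CC1=O.[Li+]
F8 | step 15 | C8 acetate of the hydroxy butenolide | O=C1OC([C@](C)(O[Si](CC)(CC)CC)CCC(OC(C)=O)C(C)=C)C=C1[C@@]2(C)CC[C@@H](Br)C2(C)C
F9 | step 15 | silyloxyfuran acetate | C=C(C)C(OC(C)=O)CC[C@@](C)(O[Si](CC)(CC)CC)c1oc(O[Si](C(C)C)(C(C)C)C(C)C)c([C@@]2(C)CC[C@@H](Br)C2(C)C)c1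
F10 | step 15 | silyloxyfuran alcohol | C=C(C)C(O)CC[C@@](C)(O[Si](CC)(CC)CC)c1oc(O[Si](C(C)C)(C(C)C)C(C)C)c([C@@]2(C)CC[C@@H](Br)C2(C)C)c1
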